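**Retrosynthetic overview**

1. Target 26 ⇐ lactonisation (C11–OH onto the C13 ester) of β-hydroxy ketone 25 ⇐ N–O hydrogenolysis of macrocyclic isoxazoline 24.
2. 24 ⇐ intramolecular nitrile oxide–(Z)-alkene [3+2] cycloaddition of 23 (from oxime 22). This key step closes the 11-membered ring and the isoxazoline together, forms C9–C10 and C11–O, and sets C10 and C11.
3. 22 ⇐ side-chain lactone from acid 15 plus a Roche-type zinc reagent (C20 bought), then Felkin reduction (C18); the (Z)-alkene comes from a Wittig reaction on the C11 aldehyde (lactol 12).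
4. 12 ⇐ diol cleavage of 10 ⇐ tandem Michael addition/methylation of the lactam enolate of 4 onto butenolide 6 (sets C1, C12, C13; the butenolide stereocentre is then excised).
5. Ring order: pyrrolidinone (bought as L-pyroglutaminol) → relay butyrolactone → side-chain lactone → isoxazoline + 11-membered ring in one step → fused lactone.

The target is tuberostemonone. Position labels follow its usual numbering: pyrrolidinone C1–C2–C3–N4–C9a(=O); N4–C5…C8–C9(=O)–C10(Et)–C11(O)–C12–C13(Me)–C14(=O); side-chain lactone C18(O)–C19–C20(Me)–C21(=O).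

Assumption: 1, 3, 5 and 16 are catalogue compounds; LDA, NaHMDS, TBAF and L-Selectride are used as bought solutions.

**Route**

Step 1
Reactants: 1 (S)-5-(hydroxymethyl)pyrrolidin-2-one
Product: 2 (S)-5-[(tert-butyldimethylsilyloxy)methyl]pyrrolidin-2-one
Conditions: TBSCl, imidazole, DMF, rt
Reagents that add atoms: tert-butyldimethylsilyl chloride, CC(C)(C)[Si](C)(C)Cl
Why: Imidazole-promoted silylation of the primary alcohol masks the only O–H before the N-alkylation and enolate steps and touches no stereocentre.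

Step 2
Reactants: 2 (S)-5-[(tert-butyldimethylsilyloxy)methyl]pyrrolidin-2-one; 3 2-(4-bromobutyl)-1,3-dioxolane
Product: 4 (S)-5-[(tert-butyldimethylsilyloxy)methyl]-1-[4-(1,3-dioxolan-2-yl)butyl]pyrrolidin-2-one
Conditions: NaH, DMF, 0 °C; then 3, rt
Reagents that add atoms: none
Why: SN2 N-alkylation of the sodium lactamate by the primary bromide installs C5–C9 with C9 masked as a base-stable acetal, and the C3 stereocentre is not acidic.

Step 3
Reactants: 5 (S)-5-(hydroxymethyl)furan-2(5H)-one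
Product: 6 (S)-5-[(tert-butyldimethylsilyloxy)methyl]furan-2(5H)-one
Conditions: TBSCl, imidazole, CH2Cl2, 0 °C
Reagents that add atoms: tert-butyldimethylsilyl chloride, CC(C)(C)[Si](C)(C)Cl
Why: Silylation gives the standard chiral butenolide acceptor whose bulky CH2OTBS group blocks one face.

Step 4
Reactants: 4 (S)-5-[(tert-butyldimethylsilyloxy)methyl]-1-[4-(1,3-dioxolan-2-yl)butyl]pyrrolidin-2-one; 6 (S)-5-[(tert-butyldimethylsilyloxy)methyl]furan-2(5H)-one
Product: 9 (3S,5S)-5-[(tert-butyldimethylsilyloxy)methyl]-3-{(2S,3S,4S)-2-[(tert-butyldimethylsilyloxy)methyl]-4-methyl-5-oxooxolan-3-yl}-1-[4-(1,3-dioxolan-2-yl)butyl]pyrrolidin-2-one, via lactam lithium enolate 7 (not isolated), via lactone lithium enolate 8 (not isolated)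
Conditions: LDA, THF, −78 °C; 6, −78 °C; then MeI, DMPU, −78 → −30 °C
Reagents that add atoms: iodomethane, CI
Why: In this tandem Michael addition/enolate alkylation the lactam enolate attacks the butenolide β-carbon anti to CH2OTBS (sets C12) from its own face anti to the C3 substituent (sets C1, 1,3-trans), and the resulting lactone enolate is methylated anti to the new β-substituent (sets C13).

Step 5
Reactants: 9 (the bis-silyl ether lactone above)
Product: 10 (3S,5S)-1-[4-(1,3-dioxolan-2-yl)butyl]-5-(hydroxymethyl)-3-[(2S,3S,4S)-2-(hydroxymethyl)-4-methyl-5-oxooxolan-3-yl]pyrrolidin-2-one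
Conditions: TBAF, AcOH, THF, 0 °C → rt
Reagents that add atoms: none
Why: Buffered fluoride desilylation frees both primary alcohols without touching the acetal or epimerising the lactone (any translactonised isomer converges in step 6).

Step 6
Reactants: 10 (the diol lactone above)
Product: 12 (3S,5S)-1-[4-(1,3-dioxolan-2-yl)butyl]-3-[(3S,4S)-2-hydroxy-4-methyl-5-oxooxolan-3-yl]-5-(hydroxymethyl)pyrrolidin-2-one (lactol form of the C11 aldehyde acid; anomer mixture), via lithium trihydroxy carboxylate 11 (not isolated)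
Conditions: LiOH·H2O, THF/H2O, 0 °C; NaH2PO4 to pH 7, NaIO4, 0 °C → rt; then 0.5 M HCl to pH 3, 0 °C, EtOAc
Reagents that add atoms: lithium hydroxide, [Li+].[OH-]
Why: Saponification exposes the vicinal diol and periodate (Malaprade) cleavage excises the relay stereocentre as formaldehyde, leaving the C11 aldehyde, which closes to the lactol on acidification while the N-acyl amino alcohol and the acetal are inert.

Step 7
Reactants: 12 (the lactol above)
Product: 14 methyl (2S,3S,4Z)-3-{(3S,5S)-1-[4-(1,3-dioxolan-2-yl)butyl]-5-(hydroxymethyl)-2-oxopyrrolidin-3-yl}-2-methylhept-4-enoate, via Z-alkenyl acid 13 (not isolated)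
Conditions: [Ph3PCH2CH2CH3]Br (4.0 equiv), NaHMDS (3.9 equiv), THF, −78 → 0 °C; 12, −78 °C → rt; acidic work-up; then TMSCHN2, PhMe/MeOH, 0 °C
Reagents that add atoms: propyltriphenylphosphonium bromide, CCC[P+](c1ccccc1)(c1ccccc1)c1ccccc1.[Br-]; trimethylsilyldiazomethane, C[Si](C)(C)C=[N+]=[N-]
Why: A Z-selective Wittig olefination of the lactol (reacting through its open aldehyde carboxylate) with a non-stabilised ylide gives the (Z)-butenyl group needed for the cycloaddition, and the diazoalkane then esterifies only the acid.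

Step 8
Reactants: 14 (the hydroxy ester above)
Product: 15 (2S,4S)-1-[4-(1,3-dioxolan-2-yl)butyl]-4-[(2S,3S,4Z)-1-methoxy-2-methyl-1-oxohept-4-en-3-yl]-5-oxopyrrolidine-2-carboxylic acid
Conditions: TEMPO (cat.), PhI(OAc)2, MeCN/pH 7 phosphate buffer, rt
Reagents that add atoms: water, O
Why: TEMPO/PhI(OAc)2 oxidation takes the primary alcohol through the aldehyde hydrate to the acid under near-neutral conditions that spare the Z-alkene, the acetal and the adjacent N-bearing stereocentre.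

Step 9
Reactants: 15 (the acid above); 16 methyl (R)-3-bromo-2-methylpropanoate
Product: 19 methyl (2S,3S,4Z)-3-{(3S,5S)-1-[4-(1,3-dioxolan-2-yl)butyl]-5-[(3S)-4-methoxy-3-methyl-4-oxobutanoyl]-2-oxopyrrolidin-3-yl}-2-methylhept-4-enoate, via acid chloride 17 (not isolated), via zinc homoenolate 18 (not isolated)
Conditions: 15, 1-chloro-N,N,2-trimethylprop-1-en-1-amine, CH2Cl2, 0 °C → rt; separately 16, Zn dust (TMSCl/BrCH2CH2Br-activated), LiCl, THF, 40 °C; combine, Pd(PPh3)4 (5 mol %), THF, 0 °C → rt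
Reagents that add atoms: none
Why: Neutral acid chloride formation followed by Pd-catalysed Negishi acylation with the configurationally stable β-zinc ester (γ-keto ester synthesis) brings in C19–C21 with C20 bought in 16, and N-alkyl pyroglutamoyl chlorides are slow to racemise.

Step 10
Reactants: 19 (the keto diester above)
Product: 21 methyl (2S,3S,4Z)-3-{(3S,5S)-1-[4-(1,3-dioxolan-2-yl)butyl]-5-[(2S,4S)-4-methyl-5-oxooxolan-2-yl]-2-oxopyrrolidin-3-yl}-2-methylhept-4-enoate, via lithium alkoxide 20 (not isolated)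
Conditions: L-Selectride, THF, −78 °C; warm to 0 °C; AcOH quench
Reagents that add atoms: none
Why: L-Selectride reduces only the ketone under polar Felkin–Anh control (lactam N anti to the hydride, attack past H) to give the 18S alkoxide, which lactonises on warming onto the γ-ester only.

Step 11
Reactants: 21 (the acetal lactone above)
Product: 22 methyl (2S,3S,4Z)-3-{(3S,5S)-1-[5-(hydroxyimino)pentyl]-5-[(2S,4S)-4-methyl-5-oxooxolan-2-yl]-2-oxopyrrolidin-3-yl}-2-methylhept-4-enoate (E/Z oxime mixture)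
Conditions: NH2OH·HCl, THF/H2O, 45 °C
Reagents that add atoms: hydroxylamine hydrochloride, NO.Cl
Why: The acidic hydroxylamine salt hydrolyses the dioxolane and condenses with the released aldehyde in one pot (transoximation) at a pH where lactone, ester and alkene are stable.

Step 12
Reactants: 22 (the oxime above)
Product: 24 macrocyclic 2-isoxazoline (C9=N–O–C11, fused across C10–C11 of the new 11-membered ring; 10-ethyl; C12 bearing (S)-CH(CH3)CO2CH3; 1S,3S,10R,11R,12S,13S,18S,20S), via nitrile oxide 23 (not isolated)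
Conditions: slow addition of 22 (syringe pump) to aq. NaOCl/CH2Cl2, Et3N (cat.), 0 °C → rt, final 1 mM
Reagents that add atoms: none
Why: In this intramolecular nitrile oxide–alkene 1,3-dipolar (Huisgen) cycloaddition the dipole carbon bonds to the less hindered distal carbon C10 and O to C11, suprafacially on the (Z)-alkene and on the face carrying the tether because A(1,3) strain keeps C12–H in the alkene plane, which gives the target 10,11-configuration.

Step 13
Reactants: 24 (the isoxazoline above)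
Product: 26 tuberostemonone (1S,3S,10S,11R,12S,13S,18S,20S; the target), via hydroxy ketone ester 25 (not isolated)
Conditions: Raney Ni, H2 (1 atm), B(OH)3, MeOH/H2O, rt; filter; then PPTS (cat.), PhH, 40 °C
Reagents that add atoms: water, O
Why: Raney nickel hydrogenolysis of the N–O bond with boric acid-assisted imine hydrolysis unmasks the β-hydroxy ketone without epimerising C10, and the γ-hydroxy ester then closes to the cis-fused γ-lactone under mild acid catalysis.

**Compound list**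

1 | (S)-5-(hydroxymethyl)pyrrolidin-2-one (L-pyroglutaminol) | O=C1CC[C@@H](CO)N1 | starting material
2 | (S)-5-[(tert-butyldimethylsilyloxy)methyl]pyrrolidin-2-one | O=C1CC[C@@H](CO[Si](C)(C)C(C)(C)C)N1 | intermediate
3 | 2-(4-bromobutyl)-1,3-dioxolane | BrCCCCC1OCCO1 | starting material
4 | (S)-5-[(tert-butyldimethylsilyloxy)methyl]-1-[4-(1,3-dioxolan-2-yl)butyl]pyrrolidin-2-one | O=C1CC[C@@H](CO[Si](C)(C)C(C)(C)C)N1CCCCC2OCCO2 | intermediate
5 | (S)-5-(hydroxymethyl)furan-2(5H)-one | O=C1C=C[C@@H](CO)O1 | starting material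
6 | (S)-5-[(tert-butyldimethylsilyloxy)methyl]furan-2(5H)-one | O=C1C=C[C@@H](CO[Si](C)(C)C(C)(C)C)O1 | intermediate
7 | lithium enolate of lactam 4 | [Li]OC1=CC[C@@H](CO[Si](C)(C)C(C)(C)C)N1CCCCC2OCCO2 | intermediate (not isolated)
8 | lithium lactone enolate of the Michael adduct (des-methyl 9) | O1CCOC1CCCCN1C(=O)[C@@H](C[C@H]1CO[Si](C)(C)C(C)(C)C)[C@@H]1[C@@H](CO[Si](C)(C)C(C)(C)C)OC(O[Li])=C1 | intermediate (not isolated)
9 | (3S,5S)-5-[(tert-butyldimethylsilyloxy)methyl]-3-{(2S,3S,4S)-2-[(tert-butyldimethylsilyloxy)methyl]-4-methyl-5-oxooxolan-3-yl}-1-[4-(1,3-dioxolan-2-yl)butyl]pyrrolidin-2-one | O1CCOC1CCCCN1C(=O)[C@@H](C[C@H]1CO[Si](C)(C)C(C)(C)C)[C@@H]1[C@@H](CO[Si](C)(C)C(C)(C)C)OC(=O)[C@H]1C | intermediate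
10 | (3S,5S)-1-[4-(1,3-dioxolan-2-yl)butyl]-5-(hydroxymethyl)-3-[(2S,3S,4S)-2-(hydroxymethyl)-4-methyl-5-oxooxolan-3-yl]pyrrolidin-2-one | O1CCOC1CCCCN1C(=O)[C@@H](C[C@H]1CO)[C@@H]1[C@@H](CO)OC(=O)[C@H]1C | intermediate
11 | lithium (2S,3S,4S)-3-{(3S,5S)-1-[4-(1,3-dioxolan-2-yl)butyl]-5-(hydroxymethyl)-2-oxopyrrolidin-3-yl}-4,5-dihydroxy-2-methylpentanoate | O1CCOC1CCCCN1C(=O)[C@@H](C[C@H]1CO)[C@H]([C@H](O)CO)[C@H](C)C(=O)O[Li] | intermediate (not isolated)
12 | (3S,5S)-1-[4-(1,3-dioxolan-2-yl)butyl]-3-[(3S,4S)-2-hydroxy-4-methyl-5-oxooxolan-3-yl]-5-(hydroxymethyl)pyrrolidin-2-one (lactol, anomer mixture) | O1CCOC1CCCCN1C(=O)[C@@H](C[C@H]1CO)[C@@H]1C(O)OC(=O)[C@H]1C | intermediate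
13 | (2S,3S,4Z)-3-{(3S,5S)-1-[4-(1,3-dioxolan-2-yl)butyl]-5-(hydroxymethyl)-2-oxopyrrolidin-3-yl}-2-methylhept-4-enoic acid | O1CCOC1CCCCN1C(=O)[C@@H](C[C@H]1CO)[C@H](/C=C\CC)[C@H](C)C(O)=O | intermediate (not isolated)
14 | methyl (2S,3S,4Z)-3-{(3S,5S)-1-[4-(1,3-dioxolan-2-yl)butyl]-5-(hydroxymethyl)-2-oxopyrrolidin-3-yl}-2-methylhept-4-enoate | O1CCOC1CCCCN1C(=O)[C@@H](C[C@H]1CO)[C@H](/C=C\CC)[C@H](C)C(=O)OC | intermediate
15 | (2S,4S)-1-[4-(1,3-dioxolan-2-yl)butyl]-4-[(2S,3S,4Z)-1-methoxy-2-methyl-1-oxohept-4-en-3-yl]-5-oxopyrrolidine-2-carboxylic acid | O1CCOC1CCCCN1C(=O)[C@@H](C[C@H]1C(O)=O)[C@H](/C=C\CC)[C@H](C)C(=O)OC | intermediate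
16 | methyl (R)-3-bromo-2-methylpropanoate | BrC[C@H](C)C(=O)OC | starting material
17 | acid chloride of 15 | O1CCOC1CCCCN1C(=O)[C@@H](C[C@H]1C(Cl)=O)[C@H](/C=C\CC)[C@H](C)C(=O)OC | intermediate (not isolated)
18 | (R)-(3-methoxy-2-methyl-3-oxopropyl)zinc bromide | Br[Zn]C[C@H](C)C(=O)OC | intermediate (not isolated)
19 | methyl (2S,3S,4Z)-3-{(3S,5S)-1-[4-(1,3-dioxolan-2-yl)butyl]-5-[(3S)-4-methoxy-3-methyl-4-oxobutanoyl]-2-oxopyrrolidin-3-yl}-2-methylhept-4-enoate | O1CCOC1CCCCN1C(=O)[C@@H](C[C@H]1C(=O)C[C@H](C)C(=O)OC)[C@H](/C=C\CC)[C@H](C)C(=O)OC | intermediate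
20 | lithium alkoxide of the (18S)-γ-hydroxy diester from 19 | O1CCOC1CCCCN1C(=O)[C@@H](C[C@H]1[C@@H](O[Li])C[C@H](C)C(=O)OC)[C@H](/C=C\CC)[C@H](C)C(=O)OC | intermediate (not isolated)
21 | methyl (2S,3S,4Z)-3-{(3S,5S)-1-[4-(1,3-dioxolan-2-yl)butyl]-5-[(2S,4S)-4-methyl-5-oxooxolan-2-yl]-2-oxopyrrolidin-3-yl}-2-methylhept-4-enoate | O1CCOC1CCCCN1C(=O)[C@@H](C[C@H]1[C@@H]1C[C@H](C)C(=O)O1)[C@H](/C=C\CC)[C@H](C)C(=O)OC | intermediate
22 | methyl (2S,3S,4Z)-3-{(3S,5S)-1-[5-(hydroxyimino)pentyl]-5-[(2S,4S)-4-methyl-5-oxooxolan-2-yl]-2-oxopyrrolidin-3-yl}-2-methylhept-4-enoate | ON=CCCCCN1C(=O)[C@@H](C[C@H]1[C@@H]1C[C@H](C)C(=O)O1)[C@H](/C=C\CC)[C@H](C)C(=O)OC | intermediate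
23 | nitrile oxide from 22 (C9≡N+–O−) | [O-][N+]#CCCCCN1C(=O)[C@@H](C[C@H]1[C@@H]1C[C@H](C)C(=O)O1)[C@H](/C=C\CC)[C@H](C)C(=O)OC | intermediate (not isolated)
24 | macrocyclic 2-isoxazoline (C9=N–O–C11; 1S,3S,10R,11R,12S,13S,18S,20S), methyl ester at C14 | CC[C@@H]1C(=NO2)CCCCN3C(=O)[C@@H](C[C@H]3[C@@H]3C[C@H](C)C(=O)O3)[C@@H]([C@H](C)C(=O)OC)[C@H]12 | intermediate
25 | 11-hydroxy-9-keto macrocyclic lactam methyl ester (1S,3S,10S,11R,12S,13S,18S,20S) | CC[C@@H]1C(=O)CCCCN2C(=O)[C@@H](C[C@H]2[C@@H]2C[C@H](C)C(=O)O2)[C@@H]([C@H](C)C(=O)OC)[C@H]1O | intermediate (not isolated)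
26 | tuberostemonone (1S,3S,10S,11R,12S,13S,18S,20S) | CC[C@@H]1C(=O)CCCCN2C(=O)[C@@H](C[C@H]2[C@@H]2C[C@H](C)C(=O)O2)[C@@H]2[C@H]1OC(=O)[C@H]2C | target

**Totals and risks**

Total step count: 13. Longest linear sequence: 12 steps (1 → 2 → 4 → 9 → 10 → 12 → 14 → 15 → 19 → 21 → 22 → 24 → 26).

The three steps most likely to fail are step 12, step 4 and step 10, in that order of concern. The fallbacks are given in route order.

Step 4 (tandem Michael/methylation). The basic lactam enolate may deprotonate the γ-position of the butenolide, or face selectivity at C1 may be modest. The fallback sets out from 4 (with 6) and comes back at 9. Lactam 4 is soft-enolised with TMSOTf/Et3N in CH2Cl2 at 0 °C to the O-trimethylsilyl ketene N,O-acetal F1. F1 then adds to 6 at −78 °C under the TMSOTf already present, a non-basic Mukaiyama–Michael addition with the same facial preferences, giving after aqueous work-up the des-methyl adduct F2. The more acidic lactone α-position of F2 is then deprotonated selectively with LiHMDS (THF, −78 °C) and methylated with MeI anti to the C12 substituent to give 9.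

Step 10 (Felkin reduction). If hydride delivery gives mainly the 18R carbinol, the fallback sets out from 19 and comes back at 21 by inverting rather than retaining that centre. The reduction of 19 is run and quenched cold (NaBH4/CeCl3, MeOH, −78 °C) so that the open (18R)-hydroxy diester F3 is kept. F3 is converted with MsCl/Et3N (CH2Cl2, 0 °C) into the mesylate F4. Heating F4 in toluene with 2,6-lutidine (90 °C) lets the γ-ester carbonyl oxygen displace the mesylate with inversion (loss of methyl mesylate), giving the 18S lactone 21. A mixture of carbinols is convergent, since the 18S isomer lactonises directly.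

Step 12 (macrocyclic nitrile oxide cycloaddition). Furoxan dimerisation or the wrong regiochemistry on the internal (Z)-alkene could defeat it. The fallback sets out from 21 and comes back at 26, using an isolable dipole under thermal, reversible conditions. Acetal hydrolysis of 21 (PPTS, acetone/H2O, 50 °C) gives the aldehyde F5. Condensation with N-benzylhydroxylamine (MgSO4, CH2Cl2) gives the N-benzyl nitrone F6. Heating F6 in toluene (110 °C, 1 mM) effects the intramolecular nitrone–alkene [3+2] cycloaddition to the N-benzyl isoxazolidine F7, with the same tether and A(1,3) control and no dimerisation. Hydrogenolysis of F7 (H2, Pd(OH)2/C, MeOH) cleaves N–O and N–benzyl, and the freed C11–OH lactonises to the 9-amino lactone F8. Oxidative deamination of F8 with 3,5-di-tert-butyl-1,2-benzoquinone (MeOH/THF, then aqueous oxalic acid) gives ketone 26.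

**Further compounds**

F1 | step 4 | (S)-5-[(tert-butyldimethylsilyloxy)methyl]-1-[4-(1,3-dioxolan-2-yl)butyl]-2-(trimethylsilyloxy)-4,5-dihydro-1H-pyrrole | C[Si](C)(C)OC1=CC[C@@H](CO[Si](C)(C)C(C)(C)C)N1CCCCC2OCCO2
F2 | step 4 | (3S,5S)-5-[(tert-butyldimethylsilyloxy)methyl]-3-{(2S,3R)-2-[(tert-butyldimethylsilyloxy)methyl]-5-oxooxolan-3-yl}-1-[4-(1,3-dioxolan-2-yl)butyl]pyrrolidin-2-one | O1CCOC1CCCCN1C(=O)[C@@H](C[C@H]1CO[Si](C)(C)C(C)(C)C)[C@@H]1[C@@H](CO[Si](C)(C)C(C)(C)C)OC(=O)C1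
F3 | step 10 | (18R)-γ-hydroxy diester (open-chain C18 epimer of the carbinol from 19) | O1CCOC1CCCCN1C(=O)[C@@H](C[C@H]1[C@H](O)C[C@H](C)C(=O)OC)[C@H](/C=C\CC)[C@H](C)C(=O)OC
F4 | step 10 | (18R)-methanesulfonate of F3 | O1CCOC1CCCCN1C(=O)[C@@H](C[C@H]1[C@H](OS(C)(=O)=O)C[C@H](C)C(=O)OC)[C@H](/C=C\CC)[C@H](C)C(=O)OC
F5 | step 12 | methyl (2S,3S,4Z)-2-methyl-3-{(3S,5S)-5-[(2S,4S)-4-methyl-5-oxooxolan-2-yl]-2-oxo-1-(5-oxopentyl)pyrrolidin-3-yl}hept-4-enoate | O=CCCCCN1C(=O)[C@@H](C[C@H]1[C@@H]1C[C@H](C)C(=O)O1)[C@H](/C=C\CC)[C@H](C)C(=O)OC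
F6 | step 12 | N-benzyl nitrone of F5 | [O-][N+](Cc1ccccc1)=CCCCCN1C(=O)[C@@H](C[C@H]1[C@@H]1C[C@H](C)C(=O)O1)[C@H](/C=C\CC)[C@H](C)C(=O)OC
F7 | step 12 | macrocyclic N-benzyl isoxazolidine (C9–N(Bn)–O–C11; C9 unassigned; methyl ester at C14) | CC[C@@H]1C2CCCCN3C(=O)[C@@H](C[C@H]3[C@@H]3C[C@H](C)C(=O)O3)[C@@H]([C@H](C)C(=O)OC)[C@H]1ON2Cc1ccccc1
F8 | step 12 | 9-amino-9-deoxo-tuberostemonone (C9 unassigned) | CC[C@@H]1C(N)CCCCN2C(=O)[C@@H](C[C@H]2[C@@H]2C[C@H](C)C(=O)O2)[C@@H]2[C@H]1OC(=O)[C@H]2C
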